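**Plan**

1. Numbering used throughout: O1–O2–C3–C4–C4a–O5–C6(=O)–C7–C7a. Ring A is the 1,2-dioxane (O1, O2, C3, C4, C4a, C7a) and ring B the γ-lactone (C4a, O5, C6, C7, C7a).
2. Retrosynthesis: the hexadecyl chain is cut at C2′–C3′ (cross-metathesis, then diimide) to a C3 allyl group, and the C3–allyl bond is cut to a C3 methoxy peroxyketal. The O1–C7a bond of ring A is then cut (retro peroxy-Michael) to a butenolide carrying a hydroperoxy ketal, itself traced to a 2-methylallyl group (ozonolysis in methanol). The butenolide C7=C7a is cut to an α-hydroxy aldehyde, and C4–C3 to an epoxide opening.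
3. Forward: the C7a–C4a–C4–C3 chain is built on (R)-2-methylglycidol, ring B is closed first as a butenolide, ring A second in the key step, and the C16 chain is attached last.
4. Enabling feature: C7a is the β-carbon of the ring B butenolide (C7=C7a conjugated with C6=O) and lies three atoms (C4a, C4, C3) from the peroxide oxygen O1 carried by C3. O1 can therefore add 6-exo to C7a, and the 6/5 fusion can only be cis.
5. Stereochemistry: C4a comes from (R)-2-methylglycidol. C7a is set by C4a through the cis fusion of the key step. C3 is set by axial allylation of the bicyclic peroxycarbenium ion on the face of O5.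

Key step: step 4

Remark: 1 is assumed to be enantiomerically pure; every later stereocentre is set relative to C4a, so its enantiomeric purity is carried through unchanged.

**Step 1**
Reactants: 1 (R)-2-methylglycidol; 2 isopropenylmagnesium bromide
Product: 3 (S)-2,4-dimethylpent-4-ene-1,2-diol
Conditions: 2 (2.5 equiv), CuI (10 mol %), THF, −30 to 0 °C; aq NH4Cl
Reagents that add atoms: isopropenylmagnesium bromide (2), CC(=C)[Mg]Br
Why: Copper-catalysed SN2 opening of the epoxide by the alkenyl Grignard reagent at the unsubstituted CH2 carbon (the first equivalent of 2 only deprotonates the hydroxyl); no bond to the quaternary carbon is broken, so the stereocentre of 1 is carried unchanged into 3 as the future C4a, its descriptor changing from R to S only because the CIP priorities change.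

**Step 2**
Reactants: 3 (S)-2,4-dimethylpent-4-ene-1,2-diol
Product: 4 (S)-2-hydroxy-2,4-dimethylpent-4-enal
Conditions: (COCl)2, DMSO, CH2Cl2, −78 °C; Et3N, −78 to 0 °C; used crude
Reagents that add atoms: none
Why: Swern oxidation of the primary alcohol; the tertiary alcohol cannot be oxidized and the α-carbon is quaternary, so the aldehyde cannot epimerize, and it is used crude to limit hemiacetal dimer formation.

**Step 3**
Reactants: 4 (S)-2-hydroxy-2,4-dimethylpent-4-enal; 5 methyl bis(2,2,2-trifluoroethyl)phosphonoacetate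
Product: 7 (S)-5-methyl-5-(2-methylprop-2-en-1-yl)furan-2(5H)-one, via Z-hydroxy enoate 6 (not isolated)
Conditions: 5, KN(SiMe3)2, 18-crown-6, THF, −78 °C; then TsOH (cat.), CH2Cl2, rt
Reagents that add atoms: methyl bis(2,2,2-trifluoroethyl)phosphonoacetate (5), COC(=O)CP(=O)(OCC(F)(F)F)OCC(F)(F)F
Why: The Still–Gennari modification of the Horner–Wadsworth–Emmons reaction should give the Z-enoate 6 under kinetic control, and only this isomer can place the ester next to the tertiary hydroxyl, which closes ring B by acid-catalysed lactonization; no stereocentre is formed or touched.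

**Step 4**
Reactants: 7 (S)-5-methyl-5-(2-methylprop-2-en-1-yl)furan-2(5H)-one; 8 ozone; 9 methanol
Product: 12 (4aS,7aS)-3-methoxy-3,4a-dimethyltetrahydro-3H-furo[3,2-c][1,2]dioxin-6(4H)-one (cis-fused; both C3 epimers), via carbonyl oxide 10 (not isolated), via hydroperoxy ketal 11 (not isolated)
Conditions: O3, CH2Cl2/MeOH 4:1, −78 °C, Sudan Red 7B end point; N2 purge, concentrate at 0 °C; then Et2NH (0.5 equiv), CF3CH2OH, 0 °C to rt
Reagents that add atoms: ozone (8), [O-][O+]=O; methanol (9), CO
Why: Ozone cleaves only the electron-rich 1,1-disubstituted alkene to formaldehyde and the more substituted carbonyl oxide 10 (Criegee mechanism), and methanol traps 10 as the hydroperoxy ketal 11, which thus carries an OOH group on the future C3. Under Et2NH in CF3CH2OH the hydroperoxide oxygen O1 adds to C7a, the β-carbon of the butenolide, in a peroxy-Michael (oxa-Michael) addition, followed by protonation at C7. The closest known reaction type is the conjugate addition of α-methoxy hydroperoxides, made by ozonolysis in methanol or by perketalization, to enoates to give 3-methoxy-1,2-dioxanes, together with the addition of tertiary hydroperoxides to γ,γ-disubstituted butenolides. Ring A closes in the 6-exo-trig mode, helped by the quaternary C4a (Thorpe–Ingold effect). C7a is controlled by C4a, because the three-atom tether can reach the planar butenolide only from the face that carries the C4 methylene, so the 6/5 fusion must be cis (7a-H cis to the 4a-methyl); the ketal centre C3 forms as a mixture that is erased in step 5. The step needs chemoselectivity of ozone for the isolated alkene over the conjugated, electron-poor butenolide C=C and cleavage toward the substituted carbonyl oxide, both secured by the electron-rich dialkyl-substituted alkene carbon and the indicator end point, and O- rather than N-addition to C7a, secured by the reversibility of amine addition at this hindered β-carbon in the fluorinated alcohol.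

**Step 5**
Reactants: 12 (4aS,7aS)-3-methoxy-3,4a-dimethyltetrahydro-3H-furo[3,2-c][1,2]dioxin-6(4H)-one; 13 allyltrimethylsilane
Product: 15 (3R,4aS,7aS)-3-allyl-3,4a-dimethyltetrahydro-3H-furo[3,2-c][1,2]dioxin-6(4H)-one, via peroxycarbenium ion 14 (not isolated)
Conditions: 13 (3 equiv), TiCl4 (1.1 equiv), CH2Cl2, −78 °C; aq NaHCO3
Reagents that add atoms: allyltrimethylsilane (13), C=CC[Si](C)(C)C
Why: Hosomi–Sakurai-type allylation of a cyclic peroxyketal: TiCl4 ionizes either C3 epimer of 12 to the same peroxycarbenium ion 14 (C3=O2+), and the allylsilane should attack C3 axially through a chair-like transition state on the half-chair that keeps the 4a-methyl pseudoequatorial and the lactone oxygen O5 pseudoaxial, that is from the face of O5 (the other face would need a twist-boat or a syn-diaxial clash with the 4a-methyl), which places the allyl group cis to O5 and the 3-methyl cis to the 4a-methyl (3R).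

**Step 6**
Reactants: 15 (3R,4aS,7aS)-3-allyl-3,4a-dimethyltetrahydro-3H-furo[3,2-c][1,2]dioxin-6(4H)-one; 16 pentadec-1-ene
Product: 17 (3R,4aS,7aS)-3-(hexadec-2-en-1-yl)-3,4a-dimethyltetrahydro-3H-furo[3,2-c][1,2]dioxin-6(4H)-one (E/Z mixture)
Conditions: 16 (4 equiv), second-generation Grubbs catalyst (H2IMes)(PCy3)Cl2Ru=CHPh (5 mol %), CH2Cl2, 40 °C
Reagents that add atoms: pentadec-1-ene (16), C=CCCCCCCCCCCCCC
Why: Olefin cross-metathesis between two unhindered terminal alkenes, driven by loss of ethylene and by the excess of 16; the lactone and the fully alkylated O–O bond should be tolerated at 40 °C, no stereocentre is touched, and the E/Z mixture of the new C=C bond is removed in step 7.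

**Step 7**
Reactants: 17 (3R,4aS,7aS)-3-(hexadec-2-en-1-yl)-3,4a-dimethyltetrahydro-3H-furo[3,2-c][1,2]dioxin-6(4H)-one
Product: 18 (3R,4aS,7aS)-3-hexadecyl-3,4a-dimethyltetrahydro-3H-furo[3,2-c][1,2]dioxin-6(4H)-one
Conditions: KO2CN=NCO2K (excess, in portions), AcOH, CH2Cl2/MeOH, 0 °C to rt
Reagents that add atoms: none
Why: Diimide reduction: HN=NH generated from the azodicarboxylate and AcOH transfers H2 to the C=C bond in a concerted syn fashion and leaves untouched the lactone and the O–O bond, which catalytic hydrogenation would cleave, while the weakly acidic medium avoids base-induced Kornblum–DeLaMare or retro-Michael opening of ring A.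

**Compound list**

1 | (R)-2-methylglycidol, [(2R)-2-methyloxiran-2-yl]methanol | OC[C@]1(C)CO1 | starting material
2 | isopropenylmagnesium bromide | CC(=C)[Mg]Br | starting material
3 | (S)-2,4-dimethylpent-4-ene-1,2-diol | CC(=C)C[C@](C)(O)CO | intermediate
4 | (S)-2-hydroxy-2,4-dimethylpent-4-enal | CC(=C)C[C@](C)(O)C=O | intermediate
5 | methyl bis(2,2,2-trifluoroethyl)phosphonoacetate | COC(=O)CP(=O)(OCC(F)(F)F)OCC(F)(F)F | starting material
6 | methyl (2Z,4S)-4-hydroxy-4,6-dimethylhepta-2,6-dienoate | CC(=C)C[C@](C)(O)/C=C\C(=O)OC | intermediate (not isolated)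
7 | (S)-5-methyl-5-(2-methylprop-2-en-1-yl)furan-2(5H)-one | CC(=C)C[C@]1(C)OC(=O)C=C1 | intermediate
8 | ozone | [O-][O+]=O | starting material
9 | methanol | CO | starting material
10 | carbonyl oxide (ketone O-oxide) of (S)-5-methyl-5-(2-oxopropyl)furan-2(5H)-one | CC(=[O+][O-])C[C@]1(C)OC(=O)C=C1 | intermediate (not isolated)
11 | (5S)-5-(2-hydroperoxy-2-methoxypropyl)-5-methylfuran-2(5H)-one, both epimers at the ketal carbon | COC(C)(OO)C[C@]1(C)OC(=O)C=C1 | intermediate (not isolated)
12 | (4aS,7aS)-3-methoxy-3,4a-dimethyltetrahydro-3H-furo[3,2-c][1,2]dioxin-6(4H)-one, cis-fused, both C3 epimers | COC1(C)C[C@]2(C)OC(=O)C[C@@H]2OO1 | intermediate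
13 | allyltrimethylsilane | C=CC[Si](C)(C)C | starting material
14 | (4aS,7aS)-3,4a-dimethyl-6-oxo-4,4a,7,7a-tetrahydro-6H-furo[3,2-c][1,2]dioxin-2-ium, peroxycarbenium ion with C3=O2+ | CC1=[O+]O[C@H]2CC(=O)O[C@@]2(C)C1 | intermediate (not isolated)
15 | (3R,4aS,7aS)-3-allyl-3,4a-dimethyltetrahydro-3H-furo[3,2-c][1,2]dioxin-6(4H)-one; allyl cis to O5, 3-methyl cis to 4a-methyl and 7a-H | C=CC[C@]1(C)C[C@]2(C)OC(=O)C[C@@H]2OO1 | intermediate
16 | pentadec-1-ene | C=CCCCCCCCCCCCCC | starting material
17 | (3R,4aS,7aS)-3-(hexadec-2-en-1-yl)-3,4a-dimethyltetrahydro-3H-furo[3,2-c][1,2]dioxin-6(4H)-one, E/Z mixture | CCCCCCCCCCCCCC=CC[C@]1(C)C[C@]2(C)OC(=O)C[C@@H]2OO1 | intermediate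
18 | (3R,4aS,7aS)-3-hexadecyl-3,4a-dimethyltetrahydro-3H-furo[3,2-c][1,2]dioxin-6(4H)-one; cis-fused, 3-methyl, 4a-methyl and 7a-H on one face, hexadecyl and lactone on the other | CCCCCCCCCCCCCCCC[C@]1(C)C[C@]2(C)OC(=O)C[C@@H]2OO1 | target

**Total step count:** 7
**Longest linear sequence:** 7 steps (1 to 18)

**Steps most likely to fail**

Step 5. What may go wrong: poor facial selectivity in the capture of the peroxycarbenium ion, or Lewis-acid ionization at the ring peroxide oxygen followed by fragmentation. Fallback (sets out from 1, comes back at 18): the chain is brought in at the start and the C3–O2 bond is made by radical hydroperoxidation. Octadec-1-yne is hydrobrominated (HBr, Et4NBr, CH2Cl2) to 2-bromooctadec-1-ene F1, which with magnesium in THF gives octadec-1-en-2-ylmagnesium bromide F2. F2 opens 1 (CuI cat., THF) to (S)-2-methyl-4-methylideneicosane-1,2-diol F3. Swern oxidation gives (S)-2-hydroxy-2-methyl-4-methylideneicosanal F4. Still–Gennari olefination with 5 gives methyl (2Z,4S)-4-hydroxy-4-methyl-6-methylidenedocos-2-enoate F5, which lactonizes (TsOH cat.) to (S)-5-methyl-5-(2-methylideneoctadecyl)furan-2(5H)-one F6. Mukaiyama–Isayama hydroperoxysilylation of the 1,1-disubstituted alkene (Co(acac)2 cat., O2, Et3SiH, ClCH2CH2Cl, rt) gives (5S)-5-methyl-5-{2-methyl-2-[(triethylsilyl)peroxy]octadecyl}furan-2(5H)-one F7 as both epimers at the peroxide carbon. Bu4NF (THF, 0 °C) frees the hydroperoxide (5S)-5-(2-hydroperoxy-2-methyloctadecyl)-5-methylfuran-2(5H)-one F8. F8 closes ring A under Et2NH/CF3CH2OH by the same 6-exo peroxy-Michael addition, giving 18 and its C3 epimer (3S,4aS,7aS)-3-hexadecyl-3,4a-dimethyltetrahydro-3H-furo[3,2-c][1,2]dioxin-6(4H)-one F9, to be separated by chromatography. Control of C3 is given up in exchange for a sequence in which every step has close precedent.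

Step 4. What may go wrong: cleavage of the ozone adduct in the other direction (ketone plus formaldehyde oxide), over-oxidation of the butenolide C=C, or loss of the hydroperoxy ketal before it cyclizes. Fallback (sets out from 7, comes back at 11): the hydroperoxy ketal is made by nucleophilic perketalization of an isolated ketone. Ozonolysis of 7 in CH2Cl2 at −78 °C with Me2S work-up gives (S)-5-methyl-5-(2-oxopropyl)furan-2(5H)-one F10, whatever the direction of cleavage. Urea–hydrogen peroxide with Sc(OTf)3 (cat.) in MeOH then converts F10 into 11, which is cyclized with Et2NH/CF3CH2OH to 12 as in step 4.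

Step 6. What may go wrong: cleavage of the O–O bond at ruthenium, or catalyst deactivation, during the metathesis. Fallback (sets out from 15, comes back at 17): the chain is attached by olefination, with no ruthenium. Ozonolysis of the allyl group of 15 (O3, CH2Cl2, −78 °C; PPh3) gives 2-[(3S,4aS,7aS)-3,4a-dimethyl-6-oxohexahydrofuro[3,2-c][1,2]dioxin-3-yl]acetaldehyde F11. Wittig reaction at −78 °C with triphenyl(tetradecylidene)phosphorane F12, made from tetradecyltriphenylphosphonium bromide and NaN(SiMe3)2 in THF, gives the Z isomer of 17, which enters step 7.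

**Further compounds**

F1 | step 5 | 2-bromooctadec-1-ene | C=C(Br)CCCCCCCCCCCCCCCC
F2 | step 5 | octadec-1-en-2-ylmagnesium bromide | C=C([Mg]Br)CCCCCCCCCCCCCCCC
F3 | step 5 | (S)-2-methyl-4-methylideneicosane-1,2-diol | CCCCCCCCCCCCCCCCC(=C)C[C@](C)(O)CO
F4 | step 5 | (S)-2-hydroxy-2-methyl-4-methylideneicosanal | CCCCCCCCCCCCCCCCC(=C)C[C@](C)(O)C=O
F5 | step 5 | methyl (2Z,4S)-4-hydroxy-4-methyl-6-methylidenedocos-2-enoate | CCCCCCCCCCCCCCCCC(=C)C[C@](C)(O)/C=C\C(=O)OC
F6 | step 5 | (S)-5-methyl-5-(2-methylideneoctadecyl)furan-2(5H)-one | CCCCCCCCCCCCCCCCC(=C)C[C@]1(C)OC(=O)C=C1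
F7 | step 5 | (5S)-5-methyl-5-{2-methyl-2-[(triethylsilyl)peroxy]octadecyl}furan-2(5H)-one, both epimers at the peroxide carbon | CCCCCCCCCCCCCCCCC(C)(OO[Si](CC)(CC)CC)C[C@]1(C)OC(=O)C=C1
F8 | step 5 | (5S)-5-(2-hydroperoxy-2-methyloctadecyl)-5-methylfuran-2(5H)-one, both epimers at the peroxide carbon | CCCCCCCCCCCCCCCCC(C)(OO)C[C@]1(C)OC(=O)C=C1
F9 | step 5 | (3S,4aS,7aS)-3-hexadecyl-3,4a-dimethyltetrahydro-3H-furo[3,2-c][1,2]dioxin-6(4H)-one | CCCCCCCCCCCCCCCC[C@@]1(C)C[C@]2(C)OC(=O)C[C@@H]2OO1
F10 | step 4 | (S)-5-methyl-5-(2-oxopropyl)furan-2(5H)-one | CC(=O)C[C@]1(C)OC(=O)C=C1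
F11 | step 6 | 2-[(3S,4aS,7aS)-3,4a-dimethyl-6-oxohexahydrofuro[3,2-c][1,2]dioxin-3-yl]acetaldehyde | O=CC[C@]1(C)C[C@]2(C)OC(=O)C[C@@H]2OO1
F12 | step 6 | triphenyl(tetradecylidene)phosphorane | CCCCCCCCCCCCCC=P(c1ccccc1)(c1ccccc1)c1ccccc1
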